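**Plan**

1. Retrosynthesis: cut the C7'=C8' double bond (olefination of a C1' aldehyde), then the aryl ether bond O–C4' of the dihydrofuran ring, then C7–C8 (aldol), then C3'–C8 (aryl–CH2 coupling at an aryl iodide).
2. Forward: the aminobenzoate is turned into the 4-bromo-3-iodo ester, the acetic acid arm is joined at iodine, the aldol joins C8 to the aldehyde carbon C7, the only new ring is closed last at O–C4', and the ester is then grown into the (E)-propenol chain.
3. Enabling feature: in the 2,3-dihydrobenzofuran ring the oxygen is bound to arene carbon C4' (C7a), while both stereocentres C7 and C8 (C2 and C3) are the two sp3 ring carbons. Closure at O–C4' from a C7 carbinol and an ortho C4'–Br bond therefore touches neither centre.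
4. Stereochemistry: C7 and C8 are set together by a boron-mediated syn aldol on an (R)-4-benzyloxazolidin-2-one imide. The syn pair (C8 aryl and C7 hydroxyl on the same side of the C9–C8–C7–aryl zigzag) becomes the trans pair of ring substituents; the E alkene comes from the phosphonate olefination.

Key step: step 9

Remark: neolignan locants are used for the target atoms (C7 = C2 and C8 = C3 of the dihydrobenzofuran, C3' = C3a, C4' = C7a, C1' = C5, C5' = C7); benzoate intermediates keep ordinary benzoate locants.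

**Route**

Step 1  
Reactants: 1 methyl 4-amino-3-methoxybenzoate  
Product: 2 methyl 4-amino-3-iodo-5-methoxybenzoate  
Conditions: NIS, MeCN, 0 °C → rt, dark  
Reagents that add atoms: N-iodosuccinimide, `O=C1CCC(=O)N1I`  
Why: Electrophilic aromatic iodination is directed by the amino group, whose para position carries the ester and whose only free ortho position is C5, so iodine should enter there alone.

Step 2  
Reactants: 2 methyl 4-amino-3-iodo-5-methoxybenzoate  
Product: 4 methyl 4-bromo-3-iodo-5-methoxybenzoate, via arenediazonium bromide 3 (not isolated)  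
Conditions: NaNO2, 48% aq HBr, MeCN, 0 °C; then CuBr, 0 → 60 °C  
Reagents that add atoms: sodium nitrite, `[Na+].[O-]N=O` (terminal nitrogen of 3); hydrogen bromide, `Br` (bromine of 4)  
Why: Sandmeyer reaction, in which diazotisation followed by copper-mediated radical bromide transfer replaces the amino group by bromine and leaves the iodide and the ester untouched.

Step 3  
Reactants: 4 methyl 4-bromo-3-iodo-5-methoxybenzoate  
Product: 5 methyl 4-bromo-3-(2-tert-butoxy-2-oxoethyl)-5-methoxybenzoate  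
Conditions: BrZnCH2CO2t-Bu (commercial solution), Pd(PPh3)4 (5 mol %), THF/DMPU, 60 °C  
Reagents that add atoms: (2-tert-butoxy-2-oxoethyl)zinc bromide, `CC(C)(C)OC(=O)C[Zn]Br`  
Why: Negishi-type coupling of a Reformatsky zinc enolate, in which zerovalent palladium inserts into the carbon–iodine bond far faster than into the doubly ortho-flanked carbon–bromine bond, so only iodine should be exchanged for the acetate arm.

Step 4  
Reactants: 5 methyl 4-bromo-3-(2-tert-butoxy-2-oxoethyl)-5-methoxybenzoate  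
Product: 6 [2-bromo-3-methoxy-5-(methoxycarbonyl)phenyl]acetic acid  
Conditions: TFA, CH2Cl2, rt  
Reagents that add atoms: none  
Why: Acidolysis of the tert-butyl ester through the tert-butyl cation frees the acetic acid, while the methyl benzoate is inert to anhydrous acid.

Step 5  
Reactants: 6 [2-bromo-3-methoxy-5-(methoxycarbonyl)phenyl]acetic acid; 7 (R)-4-benzyloxazolidin-2-one  
Product: 9 methyl 3-{2-[(4R)-4-benzyl-2-oxooxazolidin-3-yl]-2-oxoethyl}-4-bromo-5-methoxybenzoate, via mixed pivalic anhydride 8 (not isolated)  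
Conditions: PivCl, Et3N, THF, −20 °C; then LiCl, 7, −20 °C → rt  
Reagents that add atoms: pivaloyl chloride, `CC(C)(C)C(Cl)=O` (its acyl group is held only in intermediate 8)  
Why: N-acylation of the oxazolidinone through a mixed anhydride under LiCl/amine activation, the nucleophile attacking the unhindered arylacetyl carbonyl and not the pivaloyl one.

Step 6  
Reactants: 9 methyl 3-{2-[(4R)-4-benzyl-2-oxooxazolidin-3-yl]-2-oxoethyl}-4-bromo-5-methoxybenzoate; 10 3,4,5-trimethoxybenzaldehyde  
Product: 13 methyl 3-[(2R,3R)-1-[(4R)-4-benzyl-2-oxooxazolidin-3-yl]-3-hydroxy-1-oxo-3-(3,4,5-trimethoxyphenyl)propan-2-yl]-4-bromo-5-methoxybenzoate, via Z-dibutylboron enolate 11 (not isolated), via dibutylboron aldolate 12 (not isolated)  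
Conditions: Bu2BOTf, i-Pr2NEt, CH2Cl2, 0 °C; 10, −78 → 0 °C; then aq NaH2PO4/Na2HPO4 buffer (pH 7), MeOH, 30% H2O2, 0 °C  
Reagents that add atoms: dibutylboron triflate, `CCCCB(CCCC)OS(=O)(=O)C(F)(F)F` (the Bu2B group is held only in intermediates 11 and 12)  
Why: Evans syn aldol reaction, in which soft enolisation gives the Z boron enolate and a closed Zimmerman–Traxler chair, with the oxazolidinone carbonyl turned away from the enolate oxygen, lets the aldehyde approach the face opposite the benzyl group, setting C8 and C7 together as the (2R,3R) syn pair.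

Step 7  
Reactants: 13 methyl 3-[(2R,3R)-1-[(4R)-4-benzyl-2-oxooxazolidin-3-yl]-3-hydroxy-1-oxo-3-(3,4,5-trimethoxyphenyl)propan-2-yl]-4-bromo-5-methoxybenzoate  
Product: 14 methyl 4-bromo-3-[(1R,2S)-1,3-dihydroxy-1-(3,4,5-trimethoxyphenyl)propan-2-yl]-5-methoxybenzoate  
Conditions: NaBH4, THF/H2O (4:1), 0 °C → rt  
Reagents that add atoms: none  
Why: Borohydride reduction of the activated imide carbonyl, far more electrophilic than the aryl methyl ester, should turn C9 into CH2OH and release the auxiliary without touching either stereocentre (the C8 descriptor changes from R to S only because C9 drops in rank).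

Step 8  
Reactants: 14 methyl 4-bromo-3-[(1R,2S)-1,3-dihydroxy-1-(3,4,5-trimethoxyphenyl)propan-2-yl]-5-methoxybenzoate  
Product: 15 methyl 4-bromo-3-[(1R,2S)-1-hydroxy-1-(3,4,5-trimethoxyphenyl)-3-(triisopropylsilyloxy)propan-2-yl]-5-methoxybenzoate  
Conditions: TIPSCl, imidazole, DMF, 0 °C → rt  
Reagents that add atoms: triisopropylsilyl chloride, `CC(C)[Si](Cl)(C(C)C)C(C)C`  
Why: Chemoselective silylation, in which the bulky silyl chloride reacts with the unhindered primary C9 hydroxyl much faster than with the flanked secondary benzylic C7 hydroxyl.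

Step 9  
Reactants: 15 methyl 4-bromo-3-[(1R,2S)-1-hydroxy-1-(3,4,5-trimethoxyphenyl)-3-(triisopropylsilyloxy)propan-2-yl]-5-methoxybenzoate  
Product: 16 methyl (2R,3S)-7-methoxy-3-[(triisopropylsilyloxy)methyl]-2-(3,4,5-trimethoxyphenyl)-2,3-dihydrobenzofuran-5-carboxylate  
Conditions: CuI (10 mol %), 3,4,7,8-tetramethyl-1,10-phenanthroline (20 mol %), Cs2CO3 (2 equiv), toluene, 110 °C, argon  
Reagents that add atoms: none  
Why: Caesium carbonate and the CuI/phenanthroline complex convert the C7 hydroxyl into a ligated monovalent copper alkoxide, which inserts into the neighbouring C4'–Br bond (activated by the para ester) to give a six-membered trivalent copper aryl alkoxide, and C–O reductive elimination then releases the aryl ether and returns monovalent copper. The closest known reaction type is the intramolecular Ullmann-type copper-catalysed O-arylation of ortho-halophenethyl alcohols, a standard entry to 2,3-dihydrobenzofurans that accepts secondary benzylic carbinols. The dihydrofuran ring (O, C7, C8, C3', C4') closes in a five-membered exo mode, the breaking C–Br bond lying outside the new ring. No stereocentre is created: the C7–O bond and the bonds at C8 are not touched, so C7 keeps its R configuration and the syn relation of the open chain appears as the trans relation of the C2 aryl and C3 silyloxymethyl groups. The step needs O7 to couple in preference to O9, which could close an equally small ring, and this is secured by the bulky triisopropylsilyl ether on O9, which is slow to migrate to the C7 alkoxide under carbonate base. It also needs the carbinol to escape oxidation to the ketone, which is secured by copper, whose alkoxides do not readily undergo β-hydride elimination, and by the fast five-ring closure.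

Step 10  
Reactants: 16 methyl (2R,3S)-7-methoxy-3-[(triisopropylsilyloxy)methyl]-2-(3,4,5-trimethoxyphenyl)-2,3-dihydrobenzofuran-5-carboxylate  
Product: 17 [(2R,3S)-7-methoxy-3-[(triisopropylsilyloxy)methyl]-2-(3,4,5-trimethoxyphenyl)-2,3-dihydrobenzofuran-5-yl]methanol  
Conditions: i-Bu2AlH, CH2Cl2, −78 → 0 °C; aq potassium sodium tartrate work-up  
Reagents that add atoms: none  
Why: Hydride reduction of the aromatic ester to the benzylic alcohol, to which the silyl ether, the aryl ethers and the dihydrofuran ring are inert.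

Step 11  
Reactants: 17 [(2R,3S)-7-methoxy-3-[(triisopropylsilyloxy)methyl]-2-(3,4,5-trimethoxyphenyl)-2,3-dihydrobenzofuran-5-yl]methanol  
Product: 18 (2R,3S)-7-methoxy-3-[(triisopropylsilyloxy)methyl]-2-(3,4,5-trimethoxyphenyl)-2,3-dihydrobenzofuran-5-carbaldehyde  
Conditions: MnO2, CH2Cl2, rt  
Reagents that add atoms: none  
Why: MnO2 oxidation is selective for benzylic alcohols and stops cleanly at the aldehyde.

Step 12  
Reactants: 18 (2R,3S)-7-methoxy-3-[(triisopropylsilyloxy)methyl]-2-(3,4,5-trimethoxyphenyl)-2,3-dihydrobenzofuran-5-carbaldehyde  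
Product: 19 ethyl (E)-3-[(2R,3S)-7-methoxy-3-[(triisopropylsilyloxy)methyl]-2-(3,4,5-trimethoxyphenyl)-2,3-dihydrobenzofuran-5-yl]prop-2-enoate  
Conditions: (EtO)2P(O)CH2CO2Et, NaH, THF, 0 °C; then 18, 0 °C → rt  
Reagents that add atoms: triethyl phosphonoacetate, `CCOC(=O)CP(=O)(OCC)OCC`  
Why: Horner–Wadsworth–Emmons olefination with a stabilised phosphonate anion, which should give the E enoate through the reversible, thermodynamically controlled addition step.

Step 13  
Reactants: 19 ethyl (E)-3-[(2R,3S)-7-methoxy-3-[(triisopropylsilyloxy)methyl]-2-(3,4,5-trimethoxyphenyl)-2,3-dihydrobenzofuran-5-yl]prop-2-enoate  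
Product: 20 (E)-3-[(2R,3S)-7-methoxy-3-[(triisopropylsilyloxy)methyl]-2-(3,4,5-trimethoxyphenyl)-2,3-dihydrobenzofuran-5-yl]prop-2-en-1-ol  
Conditions: i-Bu2AlH, CH2Cl2, −78 °C; aq potassium sodium tartrate work-up  
Reagents that add atoms: none  
Why: 1,2-Reduction of the α,β-unsaturated ester by the aluminium hydride at low temperature should give the allylic alcohol with the E geometry retained.

Step 14  
Reactants: 20 (E)-3-[(2R,3S)-7-methoxy-3-[(triisopropylsilyloxy)methyl]-2-(3,4,5-trimethoxyphenyl)-2,3-dihydrobenzofuran-5-yl]prop-2-en-1-ol  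
Product: 21 (−)-(7R,8S,7'E)-3,4,5,5'-tetramethoxy-4',7-epoxy-8,3'-neolign-7'-ene-9,9'-diol  
Conditions: Bu4NF, THF, 0 °C → rt  
Reagents that add atoms: none  
Why: Fluoride-mediated desilylation, driven by the strong Si–F bond, frees the C9 hydroxyl, and nothing else in the molecule is sensitive to fluoride under these conditions.

**Compound list**

1 | methyl 4-amino-3-methoxybenzoate | `COC(=O)c1ccc(N)c(OC)c1` | starting material  
2 | methyl 4-amino-3-iodo-5-methoxybenzoate | `COC(=O)c1cc(I)c(N)c(OC)c1` | intermediate  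
3 | 2-iodo-6-methoxy-4-(methoxycarbonyl)benzenediazonium bromide (formed in the flask) | `COC(=O)c1cc(I)c([N+]#N)c(OC)c1.[Br-]` | intermediate  
4 | methyl 4-bromo-3-iodo-5-methoxybenzoate | `COC(=O)c1cc(I)c(Br)c(OC)c1` | intermediate  
5 | methyl 4-bromo-3-(2-tert-butoxy-2-oxoethyl)-5-methoxybenzoate | `COC(=O)c1cc(CC(=O)OC(C)(C)C)c(Br)c(OC)c1` | intermediate  
6 | [2-bromo-3-methoxy-5-(methoxycarbonyl)phenyl]acetic acid | `COC(=O)c1cc(CC(=O)O)c(Br)c(OC)c1` | intermediate  
7 | (R)-4-benzyloxazolidin-2-one | `O=C1N[C@H](Cc2ccccc2)CO1` | starting material  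
8 | [2-bromo-3-methoxy-5-(methoxycarbonyl)phenyl]acetic pivalic anhydride (formed in the flask) | `COC(=O)c1cc(CC(=O)OC(=O)C(C)(C)C)c(Br)c(OC)c1` | intermediate  
9 | methyl 3-{2-[(4R)-4-benzyl-2-oxooxazolidin-3-yl]-2-oxoethyl}-4-bromo-5-methoxybenzoate | `COC(=O)c1cc(CC(=O)N2[C@H](Cc3ccccc3)COC2=O)c(Br)c(OC)c1` | intermediate  
10 | 3,4,5-trimethoxybenzaldehyde | `COc1cc(C=O)cc(OC)c1OC` | starting material  
11 | Z-dibutylboron enolate of 9 (formed in the flask) | `COC(=O)c1cc(/C=C(\OB(CCCC)CCCC)N2[C@H](Cc3ccccc3)COC2=O)c(Br)c(OC)c1` | intermediate  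
12 | O-dibutylboryl derivative of 13, the boron aldolate (formed in the flask) | `COc1cc([C@H](OB(CCCC)CCCC)[C@H](C(=O)N2[C@H](Cc3ccccc3)COC2=O)c4cc(C(=O)OC)cc(OC)c4Br)cc(OC)c1OC` | intermediate  
13 | methyl 3-[(2R,3R)-1-[(4R)-4-benzyl-2-oxooxazolidin-3-yl]-3-hydroxy-1-oxo-3-(3,4,5-trimethoxyphenyl)propan-2-yl]-4-bromo-5-methoxybenzoate | `COc1cc([C@H](O)[C@H](C(=O)N2[C@H](Cc3ccccc3)COC2=O)c4cc(C(=O)OC)cc(OC)c4Br)cc(OC)c1OC` | intermediate  
14 | methyl 4-bromo-3-[(1R,2S)-1,3-dihydroxy-1-(3,4,5-trimethoxyphenyl)propan-2-yl]-5-methoxybenzoate | `COc1cc([C@H](O)[C@H](CO)c2cc(C(=O)OC)cc(OC)c2Br)cc(OC)c1OC` | intermediate  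
15 | methyl 4-bromo-3-[(1R,2S)-1-hydroxy-1-(3,4,5-trimethoxyphenyl)-3-(triisopropylsilyloxy)propan-2-yl]-5-methoxybenzoate | `COc1cc([C@H](O)[C@H](CO[Si](C(C)C)(C(C)C)C(C)C)c2cc(C(=O)OC)cc(OC)c2Br)cc(OC)c1OC` | intermediate  
16 | methyl (2R,3S)-7-methoxy-3-[(triisopropylsilyloxy)methyl]-2-(3,4,5-trimethoxyphenyl)-2,3-dihydrobenzofuran-5-carboxylate | `COc1cc([C@@H]2Oc3c(OC)cc(C(=O)OC)cc3[C@H]2CO[Si](C(C)C)(C(C)C)C(C)C)cc(OC)c1OC` | intermediate  
17 | [(2R,3S)-7-methoxy-3-[(triisopropylsilyloxy)methyl]-2-(3,4,5-trimethoxyphenyl)-2,3-dihydrobenzofuran-5-yl]methanol | `COc1cc([C@@H]2Oc3c(OC)cc(CO)cc3[C@H]2CO[Si](C(C)C)(C(C)C)C(C)C)cc(OC)c1OC` | intermediate  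
18 | (2R,3S)-7-methoxy-3-[(triisopropylsilyloxy)methyl]-2-(3,4,5-trimethoxyphenyl)-2,3-dihydrobenzofuran-5-carbaldehyde | `COc1cc([C@@H]2Oc3c(OC)cc(C=O)cc3[C@H]2CO[Si](C(C)C)(C(C)C)C(C)C)cc(OC)c1OC` | intermediate  
19 | ethyl (E)-3-[(2R,3S)-7-methoxy-3-[(triisopropylsilyloxy)methyl]-2-(3,4,5-trimethoxyphenyl)-2,3-dihydrobenzofuran-5-yl]prop-2-enoate | `COc1cc([C@@H]2Oc3c(OC)cc(/C=C/C(=O)OCC)cc3[C@H]2CO[Si](C(C)C)(C(C)C)C(C)C)cc(OC)c1OC` | intermediate  
20 | (E)-3-[(2R,3S)-7-methoxy-3-[(triisopropylsilyloxy)methyl]-2-(3,4,5-trimethoxyphenyl)-2,3-dihydrobenzofuran-5-yl]prop-2-en-1-ol | `COc1cc([C@@H]2Oc3c(OC)cc(/C=C/CO)cc3[C@H]2CO[Si](C(C)C)(C(C)C)C(C)C)cc(OC)c1OC` | intermediate  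
21 | (−)-(7R,8S,7'E)-3,4,5,5'-tetramethoxy-4',7-epoxy-8,3'-neolign-7'-ene-9,9'-diol, i.e. (E)-3-[(2R,3S)-3-(hydroxymethyl)-7-methoxy-2-(3,4,5-trimethoxyphenyl)-2,3-dihydrobenzofuran-5-yl]prop-2-en-1-ol | `COc1cc([C@@H]2Oc3c(OC)cc(/C=C/CO)cc3[C@H]2CO)cc(OC)c1OC` | target  

**Step count and risks**

Total step count: 14. Longest linear sequence: 14 steps (1 → 21); 7 and 10 enter as purchased materials.

Steps most likely to fail:

1. Step 9. Insertion of copper into the C4'–Br bond, which is flanked on both sides, may be slow. Protodebromination could then overtake the etherification, as could base-induced transfer of the silyl group from O9 to O7 followed by closure through O9. The fallback sets out from 15, returns at 16 and closes the ring from the other side, at O–C7. Miyaura borylation of 15 (B2pin2, PdCl2(dppf), KOAc, dioxane, 90 °C) should give methyl 3-[(1R,2S)-1-hydroxy-1-(3,4,5-trimethoxyphenyl)-3-(triisopropylsilyloxy)propan-2-yl]-5-methoxy-4-(4,4,5,5-tetramethyl-1,3,2-dioxaborolan-2-yl)benzoate F1. Oxidation (NaBO3·4H2O, THF/H2O, rt) should give methyl 4-hydroxy-3-[(1R,2S)-1-hydroxy-1-(3,4,5-trimethoxyphenyl)-3-(triisopropylsilyloxy)propan-2-yl]-5-methoxybenzoate F2. Catalytic TsOH in CH2Cl2 at 0 °C should then ionise the trimethoxybenzylic carbinol; the phenol is expected to capture the cation anti to the C8 substituent and, the closure being reversible, to settle on the trans ether 16.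

2. Step 6. The ortho-bromoaryl group may slow soft enolisation or loosen the closed transition state, eroding facial and syn selectivity, and the adduct may revert by retro-aldol cleavage during the oxidative work-up. The fallback sets out from 6, returns at 14 and uses a titanium enolate of a thiazolidinethione in place of the boron enolate. Coupling of 6 with (R)-4-benzyl-1,3-thiazolidine-2-thione (EDC·HCl, DMAP, CH2Cl2) should give methyl 3-{2-[(4R)-4-benzyl-2-thioxo-1,3-thiazolidin-3-yl]-2-oxoethyl}-4-bromo-5-methoxybenzoate F3. Its chlorotitanium enolate (TiCl4, i-Pr2NEt, N-methyl-2-pyrrolidinone, CH2Cl2, 0 °C) should add to 10 through a non-chelated chair to give methyl 3-[(2R,3R)-1-[(4R)-4-benzyl-2-thioxo-1,3-thiazolidin-3-yl]-3-hydroxy-1-oxo-3-(3,4,5-trimethoxyphenyl)propan-2-yl]-4-bromo-5-methoxybenzoate F4. This adduct needs no oxidative work-up and should be reduced by NaBH4 in THF/EtOH at 0 °C directly to 14.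

3. Step 7. In the basic borohydride medium the C7 alkoxide may fragment by retro-aldol cleavage (the α-aryl enolate is a good leaving group), C8 may epimerise, or the aryl ester may be partly reduced. The fallback sets out from 13, returns at 14 and separates auxiliary removal from reduction. Hydrolysis with LiOH/H2O2 (THF/H2O, 0 °C) should give (2R,3R)-2-[2-bromo-3-methoxy-5-(methoxycarbonyl)phenyl]-3-hydroxy-3-(3,4,5-trimethoxyphenyl)propanoic acid F5. Reduction of the carboxylic acid with BH3·SMe2 (THF, 0 °C → rt), which leaves the methyl ester alone, should then give 14.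

**Further compounds**

F1 | step 9 | methyl 3-[(1R,2S)-1-hydroxy-1-(3,4,5-trimethoxyphenyl)-3-(triisopropylsilyloxy)propan-2-yl]-5-methoxy-4-(4,4,5,5-tetramethyl-1,3,2-dioxaborolan-2-yl)benzoate | `COc1cc([C@H](O)[C@H](CO[Si](C(C)C)(C(C)C)C(C)C)c2cc(C(=O)OC)cc(OC)c2B3OC(C)(C)C(C)(C)O3)cc(OC)c1OC`  
F2 | step 9 | methyl 4-hydroxy-3-[(1R,2S)-1-hydroxy-1-(3,4,5-trimethoxyphenyl)-3-(triisopropylsilyloxy)propan-2-yl]-5-methoxybenzoate | `COc1cc([C@H](O)[C@H](CO[Si](C(C)C)(C(C)C)C(C)C)c2cc(C(=O)OC)cc(OC)c2O)cc(OC)c1OC`  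
F3 | step 6 | methyl 3-{2-[(4R)-4-benzyl-2-thioxo-1,3-thiazolidin-3-yl]-2-oxoethyl}-4-bromo-5-methoxybenzoate | `COC(=O)c1cc(CC(=O)N2[C@H](Cc3ccccc3)CSC2=S)c(Br)c(OC)c1`  
F4 | step 6 | methyl 3-[(2R,3R)-1-[(4R)-4-benzyl-2-thioxo-1,3-thiazolidin-3-yl]-3-hydroxy-1-oxo-3-(3,4,5-trimethoxyphenyl)propan-2-yl]-4-bromo-5-methoxybenzoate | `COc1cc([C@H](O)[C@H](C(=O)N2[C@H](Cc3ccccc3)CSC2=S)c4cc(C(=O)OC)cc(OC)c4Br)cc(OC)c1OC`  
F5 | step 7 | (2R,3R)-2-[2-bromo-3-methoxy-5-(methoxycarbonyl)phenyl]-3-hydroxy-3-(3,4,5-trimethoxyphenyl)propanoic acid | `COc1cc([C@H](O)[C@H](C(=O)O)c2cc(C(=O)OC)cc(OC)c2Br)cc(OC)c1OC`  
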